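**Retrosynthetic overview**

1. Target 21 ⇐ diol 20 ⇐ cyclopentene 17, in which the three oxygenated carbons are told apart: the Et3SiO-methyl group on C1 becomes the acetate, and the two TBSO-methyl groups (on C2 and in the side chain) become the two aldehydes.
2. Key disconnection: the ring bond between the two ring CH2 groups (C4–C5). The enabling feature is that the C1=C2 double bond lies between the C5 methylene and the ring stereocentre C3. C2, C3 and C4 can therefore be held as a cyclopropane that carries on C2 a 1,1-disubstituted vinyl group made of C1 and C5; a formal 1,3-shift of C4 from C2 to C5 (17 ⇐ vinylcyclopropane 16) builds the five-membered ring and the tetrasubstituted alkene at once.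
3. The vinylcyclopropane ⇐ terminal alkene 7 (C3=C4) + vinyldiazoacetate 13 (C5, C1, C2 and both oxygenated one-carbon arms) by catalyst-controlled cyclopropanation, which sets C3.
4. Alkene 7 ⇐ aldehyde 4 (from geranyl bromide) by organocatalytic α-hydroxymethylation, which sets the side-chain stereocentre; 13 ⇐ 2-bromoallyl alcohol + methyl bromoacetate.
5. Ring order: cyclopropane (step 9), then its expansion to the cyclopentene (step 12); no other ring is made.

Key step: step 12

Remark on the chemistry: ring locants are those of the target (C1 bears the acetoxymethyl group, C2 the formyl group, C3 the side chain, C4 and C5 are the ring CH2 groups); both enantiomers of Rh2(DOSP)4 and of α,α-diphenylprolinol trimethylsilyl ether, and the Grignard solution 2, are assumed to be commercial.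

**Step 1**
Reactants: 1 geranyl bromide; 2 [2-(1,3-dioxolan-2-yl)ethyl]magnesium bromide
Product: 3 2-[(4E)-5,9-dimethyldeca-4,8-dien-1-yl]-1,3-dioxolane
Conditions: Li2CuCl4 (3 mol%), THF, −20 to 0 °C
Reagents that add atoms: none
Why: Copper-catalysed sp3–sp3 cross-coupling of a Grignard reagent with a primary allylic bromide should join the two carbons at the unhindered allylic CH2 and leave the (E)-trisubstituted double bond untouched.

**Step 2**
Reactants: 3 2-[(4E)-5,9-dimethyldeca-4,8-dien-1-yl]-1,3-dioxolane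
Product: 4 (5E)-6,10-dimethylundeca-5,9-dienal
Conditions: 1 M aq. HCl, THF, rt
Reagents that add atoms: water, O
Why: Acid-catalysed acetal hydrolysis should release the aldehyde, the isolated trisubstituted alkenes being inert to dilute acid at room temperature.

**Step 3**
Reactants: 4 (5E)-6,10-dimethylundeca-5,9-dienal
Product: 5 (2S,5E)-2-(hydroxymethyl)-6,10-dimethylundeca-5,9-dienal
Conditions: (R)-α,α-diphenylprolinol trimethylsilyl ether (20 mol%), 37% aq. formaldehyde, pH 7 phosphate buffer, toluene, rt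
Reagents that add atoms: formaldehyde, C=O
Why: Enamine-mediated cross-aldol addition to formaldehyde (organocatalytic α-hydroxymethylation): the diphenyl(silyloxy)methyl group of the catalyst shields one face of the (E)-enamine, so formaldehyde should add to the open face and set the (S) centre that becomes the side-chain stereocentre; the (R)-catalyst is chosen by analogy with the known facial preference of this catalyst family.

**Step 4**
Reactants: 5 (2S,5E)-2-(hydroxymethyl)-6,10-dimethylundeca-5,9-dienal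
Product: 6 (2S,5E)-2-({[tert-butyl(dimethyl)silyl]oxy}methyl)-6,10-dimethylundeca-5,9-dienal
Conditions: TBSCl, imidazole, CH2Cl2, 0 °C (crude 5 used at once)
Reagents that add atoms: tert-butyl(chloro)dimethylsilane, CC(C)(C)[Si](C)(C)Cl
Why: Silylation of the primary alcohol under mild base should trap the sensitive β-hydroxy aldehyde before it can dehydrate or oligomerise.

**Step 5**
Reactants: 6 (2S,5E)-2-({[tert-butyl(dimethyl)silyl]oxy}methyl)-6,10-dimethylundeca-5,9-dienal
Product: 7 tert-butyl{[(2R,5E)-2-ethenyl-6,10-dimethylundeca-5,9-dien-1-yl]oxy}dimethylsilane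
Conditions: Ph3PCH3Br, KN(SiMe3)2, THF, −78 to 0 °C
Reagents that add atoms: methyltriphenylphosphonium bromide (as its ylide), C[P+](c1ccccc1)(c1ccccc1)c1ccccc1.[Br-]
Why: Wittig methylenation at low temperature should convert the aldehyde into the terminal vinyl group (the future C3=C4 unit) without epimerising the adjacent centre; the descriptor changes from S to R only because the priorities change.

**Step 6**
Reactants: 8 2-bromoprop-2-en-1-ol
Product: 9 [(2-bromoprop-2-en-1-yl)oxy]triethylsilane
Conditions: Et3SiCl, imidazole, CH2Cl2, 0 °C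
Reagents that add atoms: chloro(triethyl)silane, CC[Si](CC)(CC)Cl
Why: Standard silylation; the triethylsilyl ether is chosen because it has no activated C–H bond near the later carbene centre and can be removed before a tert-butyldimethylsilyl ether.

**Step 7**
Reactants: 9 [(2-bromoprop-2-en-1-yl)oxy]triethylsilane; 10 methyl bromoacetate
Product: 12 methyl 3-{[(triethylsilyl)oxy]methyl}but-3-enoate, via zinc enolate 11 (not isolated)
Conditions: Zn dust (Me3SiCl-activated), THF, 40 °C; then 9, Pd(dba)2 (2 mol%), P(t-Bu)3 (4 mol%), rt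
Reagents that add atoms: none
Why: Reformatsky reagent formation followed by Negishi-type coupling of the zinc enolate with the vinyl bromide on zerovalent palladium should give the β,γ-unsaturated ester, the neutral zinc enolate being too weakly basic to move the double bond into conjugation.

**Step 8**
Reactants: 12 methyl 3-{[(triethylsilyl)oxy]methyl}but-3-enoate
Product: 13 methyl 2-diazo-3-{[(triethylsilyl)oxy]methyl}but-3-enoate
Conditions: 4-acetamidobenzenesulfonyl azide, DBU, MeCN, 0 °C; used cold and at once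
Reagents that add atoms: 4-acetamidobenzenesulfonyl azide, CC(=O)Nc1ccc(cc1)S(=O)(=O)N=[N+]=[N-]
Why: Regitz diazo transfer to the doubly activated (allylic and α-ester) methylene should give the vinyldiazoacetate, which is not stored because such compounds slowly close to pyrazoles.

**Step 9**
Reactants: 7 tert-butyl{[(2R,5E)-2-ethenyl-6,10-dimethylundeca-5,9-dien-1-yl]oxy}dimethylsilane; 13 methyl 2-diazo-3-{[(triethylsilyl)oxy]methyl}but-3-enoate
Product: 14 methyl (1R,2S)-2-[(2R,5E)-1-{[tert-butyl(dimethyl)silyl]oxy}-6,10-dimethylundeca-5,9-dien-2-yl]-1-{3-[(triethylsilyl)oxy]prop-1-en-2-yl}cyclopropane-1-carboxylate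
Conditions: Rh2(S-DOSP)4 (1 mol%), pentane, −40 °C to rt, slow addition of 13 (1.5 equiv)
Reagents that add atoms: none
Why: Catalytic asymmetric cyclopropanation by a donor/acceptor rhodium carbenoid: the carbene from 13 should add to the only monosubstituted double bond of 7 (the trisubstituted alkenes are too hindered for this bulky carbenoid), the chiral prolinate ligands choosing the alkene face so that the new ring CH carbon (later C3) is (S) and the vinyl group sits cis to the side chain; Rh2(S-DOSP)4 is taken because its mirror image is known to give the opposite series with simple terminal alkenes.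

**Step 10**
Reactants: 14 the cyclopropane ester of step 9
Product: 15 {(1R,2S)-2-[(2R,5E)-1-{[tert-butyl(dimethyl)silyl]oxy}-6,10-dimethylundeca-5,9-dien-2-yl]-1-{3-[(triethylsilyl)oxy]prop-1-en-2-yl}cyclopropyl}methanol
Conditions: i-Bu2AlH (2.5 equiv), CH2Cl2, −78 to −20 °C; aq. KNaC4H4O6
Reagents that add atoms: none
Why: Hydride reduction of the ester to the primary alcohol removes the only acceptor group, so that the next steps deal with an unactivated vinylcyclopropane; silyl ethers and alkenes are inert.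

**Step 11**
Reactants: 15 the cyclopropylmethanol of step 10
Product: 16 tert-butyldimethylsilyl ether of 15: (1R,2S)-cyclopropane bearing CH2OTBS and the 3-(triethylsilyloxy)prop-1-en-2-yl group on C1 and the (2R,5E)-1-(TBSO)-6,10-dimethylundeca-5,9-dien-2-yl chain on C2
Conditions: TBSCl, imidazole, DMF, rt
Reagents that add atoms: tert-butyl(chloro)dimethylsilane, CC(C)(C)[Si](C)(C)Cl
Why: Silylation gives both future aldehyde carbons the same, more robust protecting group, distinct from the triethylsilyl ether on the future acetate carbon.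

**Step 12**
Reactants: 16 the fully silylated vinylcyclopropane
Product: 17 tert-butyl({(2R,5E)-2-[(1S)-2-({[tert-butyl(dimethyl)silyl]oxy}methyl)-3-{[(triethylsilyl)oxy]methyl}cyclopent-2-en-1-yl]-6,10-dimethylundeca-5,9-dien-1-yl}oxy)dimethylsilane
Conditions: Ni(cod)2 (5 mol%), IPr [1,3-bis(2,6-diisopropylphenyl)imidazol-2-ylidene] (10 mol%), toluene, 60 °C
Reagents that add atoms: none
Why: Zerovalent nickel carrying the bulky carbene IPr should bind the 1,1-disubstituted vinyl group of 16 and insert into the adjacent cyclopropane bond that runs from the quaternary carbon to the unsubstituted ring CH2, and the resulting vinyl-nickelacyclobutane should open to a six-membered σ-alkyl/η3-allyl nickelacycle whose carbon–carbon reductive elimination at the former vinyl CH2 makes the C4–C5 bond and frees the catalyst. The closest known reaction type is the Ni(cod)2/N-heterocyclic-carbene-catalysed rearrangement of unactivated 1,1-disubstituted vinylcyclopropanes to cyclopentenes. The cyclopentene is closed as a three-to-five ring expansion (a formal 1,3-shift completed by reductive elimination inside the metallacycle), so no endo attack on a π bond is needed and the double bond lands between C1 and C2, tetrasubstituted and flanked by the two differentiated silyloxymethyl groups. No stereocentre is created: C3 keeps all four of its bonds and therefore its configuration from step 9, while the quaternary cyclopropane centre becomes sp2. The selectivity required is insertion into the less substituted of the two cyclopropane bonds next to the vinyl group and reductive elimination ahead of β-hydride elimination; the bulky side chain on C3, cis to the vinyl group, shields the alternative bond, and the strongly donating, bulky IPr ligand is the one known to favour reductive elimination. The trisubstituted alkenes and the silyl ethers should not engage the catalyst.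

**Step 13**
Reactants: 17 the tris-silylated cyclopentene
Product: 18 [(3S)-2-({[tert-butyl(dimethyl)silyl]oxy}methyl)-3-[(2R,5E)-1-{[tert-butyl(dimethyl)silyl]oxy}-6,10-dimethylundeca-5,9-dien-2-yl]cyclopent-1-en-1-yl]methanol
Conditions: pyridinium p-toluenesulfonate (0.2 equiv), MeOH–CH2Cl2, 0 °C
Reagents that add atoms: none
Why: Mild acid-catalysed methanolysis should cleave the primary allylic triethylsilyl ether well before either tert-butyldimethylsilyl ether, exposing only the hydroxyl that is to carry the acetate.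

**Step 14**
Reactants: 18 the C1 allylic alcohol
Product: 19 [(3S)-2-({[tert-butyl(dimethyl)silyl]oxy}methyl)-3-[(2R,5E)-1-{[tert-butyl(dimethyl)silyl]oxy}-6,10-dimethylundeca-5,9-dien-2-yl]cyclopent-1-en-1-yl]methyl acetate
Conditions: Ac2O, pyridine, DMAP (cat.), CH2Cl2, 0 °C
Reagents that add atoms: acetic anhydride, CC(=O)OC(C)=O
Why: Acylation of the single free primary alcohol installs the acetate of the target while both future aldehyde carbons are still masked.

**Step 15**
Reactants: 19 the bis-silyl acetate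
Product: 20 [(3S)-2-(hydroxymethyl)-3-[(2R,5E)-1-hydroxy-6,10-dimethylundeca-5,9-dien-2-yl]cyclopent-1-en-1-yl]methyl acetate
Conditions: HF·pyridine, pyridine, THF, 0 °C to rt
Reagents that add atoms: none
Why: Buffered fluoride-mediated desilylation should free both primary alcohols under slightly acidic conditions that neither hydrolyse nor shift the allylic acetate.

**Step 16**
Reactants: 20 the diol acetate
Product: 21 [(3S)-2-formyl-3-[(2R,5E)-6,10-dimethyl-1-oxoundeca-5,9-dien-2-yl]cyclopent-1-en-1-yl]methyl acetate (target)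
Conditions: Dess–Martin periodinane (2.6 equiv), pyridine, CH2Cl2, 0 °C to rt
Reagents that add atoms: none
Why: Dess–Martin oxidation should convert the allylic alcohol into the enal and the saturated primary alcohol into the α-branched aldehyde in one operation under buffered, non-epimerising conditions; the acetate is already in place, so no free γ-hydroxy enal (which could close to a lactol) is ever formed.

**Compound list**

1 | geranyl bromide, (2E)-1-bromo-3,7-dimethylocta-2,6-diene | BrC/C=C(\C)CCC=C(C)C | starting material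
2 | [2-(1,3-dioxolan-2-yl)ethyl]magnesium bromide (THF solution) | Br[Mg]CCC1OCCO1 | starting material
3 | 2-[(4E)-5,9-dimethyldeca-4,8-dien-1-yl]-1,3-dioxolane | C1COC(O1)CCC/C=C(\C)CCC=C(C)C | intermediate
4 | (5E)-6,10-dimethylundeca-5,9-dienal | O=CCCC/C=C(\C)CCC=C(C)C | intermediate
5 | (2S,5E)-2-(hydroxymethyl)-6,10-dimethylundeca-5,9-dienal | O=C[C@H](CO)CC/C=C(\C)CCC=C(C)C | intermediate
6 | (2S,5E)-2-({[tert-butyl(dimethyl)silyl]oxy}methyl)-6,10-dimethylundeca-5,9-dienal | O=C[C@H](CO[Si](C)(C)C(C)(C)C)CC/C=C(\C)CCC=C(C)C | intermediate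
7 | tert-butyl{[(2R,5E)-2-ethenyl-6,10-dimethylundeca-5,9-dien-1-yl]oxy}dimethylsilane | C=C[C@H](CO[Si](C)(C)C(C)(C)C)CC/C=C(\C)CCC=C(C)C | intermediate
8 | 2-bromoprop-2-en-1-ol | C=C(Br)CO | starting material
9 | [(2-bromoprop-2-en-1-yl)oxy]triethylsilane | C=C(Br)CO[Si](CC)(CC)CC | intermediate
10 | methyl bromoacetate | COC(=O)CBr | starting material
11 | bromo(2-methoxy-2-oxoethyl)zinc (Reformatsky reagent, not isolated) | COC(=O)C[Zn]Br | intermediate
12 | methyl 3-{[(triethylsilyl)oxy]methyl}but-3-enoate | COC(=O)CC(=C)CO[Si](CC)(CC)CC | intermediate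
13 | methyl 2-diazo-3-{[(triethylsilyl)oxy]methyl}but-3-enoate | COC(=O)C(=[N+]=[N-])C(=C)CO[Si](CC)(CC)CC | intermediate
14 | methyl (1R,2S)-2-[(2R,5E)-1-{[tert-butyl(dimethyl)silyl]oxy}-6,10-dimethylundeca-5,9-dien-2-yl]-1-{3-[(triethylsilyl)oxy]prop-1-en-2-yl}cyclopropane-1-carboxylate (vinyl group cis to the side chain) | COC(=O)[C@@]1(C(=C)CO[Si](CC)(CC)CC)[C@H]([C@H](CO[Si](C)(C)C(C)(C)C)CC/C=C(\C)CCC=C(C)C)C1 | intermediate
15 | {(1R,2S)-2-[(2R,5E)-1-{[tert-butyl(dimethyl)silyl]oxy}-6,10-dimethylundeca-5,9-dien-2-yl]-1-{3-[(triethylsilyl)oxy]prop-1-en-2-yl}cyclopropyl}methanol | OC[C@@]1(C(=C)CO[Si](CC)(CC)CC)[C@H]([C@H](CO[Si](C)(C)C(C)(C)C)CC/C=C(\C)CCC=C(C)C)C1 | intermediate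
16 | tert-butyldimethylsilyl ether of 15 | CC(C)(C)[Si](C)(C)OC[C@@]1(C(=C)CO[Si](CC)(CC)CC)[C@H]([C@H](CO[Si](C)(C)C(C)(C)C)CC/C=C(\C)CCC=C(C)C)C1 | intermediate
17 | tert-butyl({(2R,5E)-2-[(1S)-2-({[tert-butyl(dimethyl)silyl]oxy}methyl)-3-{[(triethylsilyl)oxy]methyl}cyclopent-2-en-1-yl]-6,10-dimethylundeca-5,9-dien-1-yl}oxy)dimethylsilane | CC[Si](CC)(CC)OCC1=C(CO[Si](C)(C)C(C)(C)C)[C@H]([C@H](CO[Si](C)(C)C(C)(C)C)CC/C=C(\C)CCC=C(C)C)CC1 | intermediate
18 | [(3S)-2-({[tert-butyl(dimethyl)silyl]oxy}methyl)-3-[(2R,5E)-1-{[tert-butyl(dimethyl)silyl]oxy}-6,10-dimethylundeca-5,9-dien-2-yl]cyclopent-1-en-1-yl]methanol | OCC1=C(CO[Si](C)(C)C(C)(C)C)[C@H]([C@H](CO[Si](C)(C)C(C)(C)C)CC/C=C(\C)CCC=C(C)C)CC1 | intermediate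
19 | [(3S)-2-({[tert-butyl(dimethyl)silyl]oxy}methyl)-3-[(2R,5E)-1-{[tert-butyl(dimethyl)silyl]oxy}-6,10-dimethylundeca-5,9-dien-2-yl]cyclopent-1-en-1-yl]methyl acetate | CC(=O)OCC1=C(CO[Si](C)(C)C(C)(C)C)[C@H]([C@H](CO[Si](C)(C)C(C)(C)C)CC/C=C(\C)CCC=C(C)C)CC1 | intermediate
20 | [(3S)-2-(hydroxymethyl)-3-[(2R,5E)-1-hydroxy-6,10-dimethylundeca-5,9-dien-2-yl]cyclopent-1-en-1-yl]methyl acetate | CC(=O)OCC1=C(CO)[C@H]([C@H](CO)CC/C=C(\C)CCC=C(C)C)CC1 | intermediate
21 | [(3S)-2-formyl-3-[(2R,5E)-6,10-dimethyl-1-oxoundeca-5,9-dien-2-yl]cyclopent-1-en-1-yl]methyl acetate | CC(=O)OCC1=C(C=O)[C@H]([C@H](C=O)CC/C=C(\C)CCC=C(C)C)CC1 | target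

**Step count and risks**

Total: 16 steps. Longest linear sequence: 13 steps (steps 1–5 and 9–16, from geranyl bromide); steps 6–8 form the three-step branch to diazo ester 13.

Steps most likely to fail:

Step 9. The electrophilic rhodium carbene may attack the allylic C–H bonds or the trisubstituted double bonds of the side chain instead of the branched terminal alkene, and facial control may be incomplete if catalyst and the existing stereocentre are mismatched. The fallback avoids a free carbene and sets out from 6 and 12, coming back at 15. The lithium dienolate of 12 (LiN(i-Pr)2, THF, −78 °C) would add through its α-carbon to aldehyde 6 to give the aldol methyl (4S,7E)-4-({[tert-butyl(dimethyl)silyl]oxy}methyl)-3-hydroxy-8,12-dimethyl-2-{3-[(triethylsilyl)oxy]prop-1-en-2-yl}trideca-7,11-dienoate F1. Dehydration with methyl N-(triethylammoniosulfonyl)carbamate (Burgess dehydration) should give, after removal of the geometric isomer, methyl (2E,4R,7E)-4-({[tert-butyl(dimethyl)silyl]oxy}methyl)-8,12-dimethyl-2-{3-[(triethylsilyl)oxy]prop-1-en-2-yl}trideca-2,7,11-trienoate F2. Reduction with i-Bu2AlH gives (2E,4R,7E)-4-({[tert-butyl(dimethyl)silyl]oxy}methyl)-8,12-dimethyl-2-{3-[(triethylsilyl)oxy]prop-1-en-2-yl}trideca-2,7,11-trien-1-ol F3. A hydroxyl-directed, enantioselective Simmons–Smith cyclopropanation (Zn(CH2I)2·DME, the chiral butylboronate of N,N,N′,N′-tetramethyltartramide in the enantiomeric form that delivers CH2 to the required face, CH2Cl2, 0 °C) is delivered by the zinc alkoxide only to the allylic double bond, leaves isolated trisubstituted alkenes alone, and should give 15.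

Step 12. Nickel may insert into the more substituted cyclopropane bond (giving the regioisomeric cyclopentene), or the nickelacycle may collapse by β-hydride or β-silyloxy elimination to open-chain dienes. The fallback makes the same ring bond by an ionic ring expansion steered by a temporary sulfur donor on the ring CH2 next to the stereocentre; it sets out from 6 and 13 and comes back at 17. Wittig reaction of 6 with Ph3P=CHSPh gives, after separation, tert-butyl(dimethyl){[(2R,5E)-6,10-dimethyl-2-[(Z)-2-(phenylsulfanyl)ethenyl]undeca-5,9-dien-1-yl]oxy}silane F4. Cyclopropanation of this electron-rich alkene with 13 under Rh2(R-DOSP)4 gives methyl 2-[(2R,5E)-1-{[tert-butyl(dimethyl)silyl]oxy}-6,10-dimethylundeca-5,9-dien-2-yl]-3-(phenylsulfanyl)-1-{3-[(triethylsilyl)oxy]prop-1-en-2-yl}cyclopropane-1-carboxylate F5. Et2AlCl (CH2Cl2, −78 °C) should open the donor–acceptor bond toward the sulfur-stabilised cation and let the dienolate close through its terminal carbon, giving methyl 5-[(2R,5E)-1-{[tert-butyl(dimethyl)silyl]oxy}-6,10-dimethylundeca-5,9-dien-2-yl]-4-(phenylsulfanyl)-2-{[(triethylsilyl)oxy]methyl}cyclopent-1-ene-1-carboxylate F6. Radical desulfurisation (Bu3SnH, AIBN, toluene, 110 °C) gives methyl (5S)-5-[(2R,5E)-1-{[tert-butyl(dimethyl)silyl]oxy}-6,10-dimethylundeca-5,9-dien-2-yl]-2-{[(triethylsilyl)oxy]methyl}cyclopent-1-ene-1-carboxylate F7. Reduction with i-Bu2AlH gives [(5S)-5-[(2R,5E)-1-{[tert-butyl(dimethyl)silyl]oxy}-6,10-dimethylundeca-5,9-dien-2-yl]-2-{[(triethylsilyl)oxy]methyl}cyclopent-1-en-1-yl]methanol F8, and silylation (TBSCl, imidazole) gives 17.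

Step 3. The β-hydroxy aldehyde can lose enantiomeric purity through reversible aldol addition and enolisation, dehydrate to the α-methylene aldehyde, or oligomerise before it is trapped. The fallback replaces catalyst control by auxiliary control; it sets out from 4 and comes back at 6. Pinnick oxidation (NaClO2, NaH2PO4, 2-methylbut-2-ene) gives (5E)-6,10-dimethylundeca-5,9-dienoic acid F9. Its mixed anhydride with pivalic acid, (5E)-6,10-dimethylundeca-5,9-dienoic pivalic anhydride F10 (t-BuCOCl, Et3N; not isolated), acylates lithiated (R)-4-benzyl-1,3-oxazolidin-2-one to give (4R)-4-benzyl-3-[(5E)-6,10-dimethylundeca-5,9-dienoyl]-1,3-oxazolidin-2-one F11. The titanium enolate (TiCl4, i-Pr2NEt, CH2Cl2, 0 °C) is hydroxymethylated with 1,3,5-trioxane on the face away from the benzyl group to give (4R)-4-benzyl-3-[(2S,5E)-2-(hydroxymethyl)-6,10-dimethylundeca-5,9-dienoyl]-1,3-oxazolidin-2-one F12. Silylation (TBSOTf, 2,6-lutidine) gives (4R)-4-benzyl-3-[(2S,5E)-2-({[tert-butyl(dimethyl)silyl]oxy}methyl)-6,10-dimethylundeca-5,9-dienoyl]-1,3-oxazolidin-2-one F13. Reductive removal of the auxiliary (LiBH4, MeOH, THF) gives (2R,5E)-2-({[tert-butyl(dimethyl)silyl]oxy}methyl)-6,10-dimethylundeca-5,9-dien-1-ol F14, and Dess–Martin oxidation gives 6.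

**Further compounds**

F1 | step 9 | methyl (4S,7E)-4-({[tert-butyl(dimethyl)silyl]oxy}methyl)-3-hydroxy-8,12-dimethyl-2-{3-[(triethylsilyl)oxy]prop-1-en-2-yl}trideca-7,11-dienoate (mixture at C2 and C3) | COC(=O)C(C(=C)CO[Si](CC)(CC)CC)C(O)[C@H](CO[Si](C)(C)C(C)(C)C)CC/C=C(\C)CCC=C(C)C
F2 | step 9 | methyl (2E,4R,7E)-4-({[tert-butyl(dimethyl)silyl]oxy}methyl)-8,12-dimethyl-2-{3-[(triethylsilyl)oxy]prop-1-en-2-yl}trideca-2,7,11-trienoate | COC(=O)/C(C(=C)CO[Si](CC)(CC)CC)=C/[C@H](CO[Si](C)(C)C(C)(C)C)CC/C=C(\C)CCC=C(C)C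
F3 | step 9 | (2E,4R,7E)-4-({[tert-butyl(dimethyl)silyl]oxy}methyl)-8,12-dimethyl-2-{3-[(triethylsilyl)oxy]prop-1-en-2-yl}trideca-2,7,11-trien-1-ol | OC/C(C(=C)CO[Si](CC)(CC)CC)=C/[C@H](CO[Si](C)(C)C(C)(C)C)CC/C=C(\C)CCC=C(C)C
F4 | step 12 | tert-butyl(dimethyl){[(2R,5E)-6,10-dimethyl-2-[(Z)-2-(phenylsulfanyl)ethenyl]undeca-5,9-dien-1-yl]oxy}silane | c1ccccc1S/C=C\[C@H](CO[Si](C)(C)C(C)(C)C)CC/C=C(\C)CCC=C(C)C
F5 | step 12 | methyl 2-[(2R,5E)-1-{[tert-butyl(dimethyl)silyl]oxy}-6,10-dimethylundeca-5,9-dien-2-yl]-3-(phenylsulfanyl)-1-{3-[(triethylsilyl)oxy]prop-1-en-2-yl}cyclopropane-1-carboxylate (vinyl group, side chain and sulfur all cis; side-chain-bearing ring carbon as in 14) | COC(=O)[C@@]1(C(=C)CO[Si](CC)(CC)CC)[C@H]([C@H](CO[Si](C)(C)C(C)(C)C)CC/C=C(\C)CCC=C(C)C)[C@@H]1Sc1ccccc1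
F6 | step 12 | methyl 5-[(2R,5E)-1-{[tert-butyl(dimethyl)silyl]oxy}-6,10-dimethylundeca-5,9-dien-2-yl]-4-(phenylsulfanyl)-2-{[(triethylsilyl)oxy]methyl}cyclopent-1-ene-1-carboxylate (ring carbon 5 as in 17, mixture at carbon 4) | COC(=O)C1=C(CO[Si](CC)(CC)CC)CC(Sc2ccccc2)[C@H]1[C@H](CO[Si](C)(C)C(C)(C)C)CC/C=C(\C)CCC=C(C)C
F7 | step 12 | methyl (5S)-5-[(2R,5E)-1-{[tert-butyl(dimethyl)silyl]oxy}-6,10-dimethylundeca-5,9-dien-2-yl]-2-{[(triethylsilyl)oxy]methyl}cyclopent-1-ene-1-carboxylate | COC(=O)C1=C(CO[Si](CC)(CC)CC)CC[C@H]1[C@H](CO[Si](C)(C)C(C)(C)C)CC/C=C(\C)CCC=C(C)C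
F8 | step 12 | [(5S)-5-[(2R,5E)-1-{[tert-butyl(dimethyl)silyl]oxy}-6,10-dimethylundeca-5,9-dien-2-yl]-2-{[(triethylsilyl)oxy]methyl}cyclopent-1-en-1-yl]methanol | OCC1=C(CO[Si](CC)(CC)CC)CC[C@H]1[C@H](CO[Si](C)(C)C(C)(C)C)CC/C=C(\C)CCC=C(C)C
F9 | step 3 | (5E)-6,10-dimethylundeca-5,9-dienoic acid | OC(=O)CCC/C=C(\C)CCC=C(C)C
F10 | step 3 | (5E)-6,10-dimethylundeca-5,9-dienoic pivalic anhydride (not isolated) | CC(C)(C)C(=O)OC(=O)CCC/C=C(\C)CCC=C(C)C
F11 | step 3 | (4R)-4-benzyl-3-[(5E)-6,10-dimethylundeca-5,9-dienoyl]-1,3-oxazolidin-2-one | O=C(CCC/C=C(\C)CCC=C(C)C)N1[C@H](Cc2ccccc2)COC1=O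
F12 | step 3 | (4R)-4-benzyl-3-[(2S,5E)-2-(hydroxymethyl)-6,10-dimethylundeca-5,9-dienoyl]-1,3-oxazolidin-2-one | O=C([C@H](CO)CC/C=C(\C)CCC=C(C)C)N1[C@H](Cc2ccccc2)COC1=O
F13 | step 3 | (4R)-4-benzyl-3-[(2S,5E)-2-({[tert-butyl(dimethyl)silyl]oxy}methyl)-6,10-dimethylundeca-5,9-dienoyl]-1,3-oxazolidin-2-one | O=C([C@H](CO[Si](C)(C)C(C)(C)C)CC/C=C(\C)CCC=C(C)C)N1[C@H](Cc2ccccc2)COC1=O
F14 | step 3 | (2R,5E)-2-({[tert-butyl(dimethyl)silyl]oxy}methyl)-6,10-dimethylundeca-5,9-dien-1-ol | OC[C@H](CO[Si](C)(C)C(C)(C)C)CC/C=C(\C)CCC=C(C)C
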